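In the north-west run the left-handed substrate fell by 7.5 percentage points between 1.00 h and 5.00 h, while the right-handed substrate fell by 0.6 points, against a reading scatter of 0.5 points.

| flask | left-handed substrate | right-handed substrate | partner | protic impurity | precatalyst | remark | time |
|---|---|---|---|---|---|---|---|
| north-west | 20 mM | 20 mM | 22 mM | 4 mM | 20 µM | run made earlier |  |
| west | 20 mM | 20 mM | 11 mM | 6 mM | 20 µM | run made earlier |  |
| blue | 20 mM | 20 mM | 22.0 mM | 6.00 mM | 20 µM |  | 15 h |
| grey | 20 mM | 20 mM | 22.0 mM | 6.00 mM | 6.0 µM |  | 15 h |

| run | time / h | right-handed substrate / % | left-handed substrate / % | left-handed product / % |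
|---|---|---|---|---|
| north-west | 1.00 | 50.4 | 50.8 | 0 |
| north-west | 2.00 | 50.0 | 48.6 | 1.6 |
| north-west | 3.00 | 50.2 | 47.0 | 2.0 |
| north-west | 4.00 | 49.5 | 45.9 | 4.7 |
| north-west | 5.00 | 49.8 | 43.3 | 6.0 |
| west | 0.500 | 49.6 | 49.5 | 0 |
| west | 1.33 | 50.0 | 49.2 | 0.1 |
| west | 2.50 | 50.0 | 48.8 | 0.4 |
| west | 4.00 | 49.9 | 47.1 | 2.4 |
| west | 5.00 | 50.0 | 47.1 | 3.5 |

(scatter of a reading: 0.5 percentage points)

- free catalyst is single-handed; left-handed substrate and right-handed substrate are mirror images of each other, charged as a racemate, each of them at the stated concentration
- the earlier runs were read with a standard deviation of 0.5 percentage points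
- on the list of suspects stand: partner + protic impurity -> quenched reagent; partner + catalyst intermediate B -> free catalyst + right-handed product; free catalyst + left-handed substrate <-> catalyst intermediate A; free catalyst + right-handed substrate <-> catalyst intermediate B; partner + catalyst intermediate A -> free catalyst + left-handed product; precatalyst -> free catalyst
- an excess is the difference of the two amounts in percent of their sum
- an excess is below zero if the other one leads
- no earlier run changes the charge of precatalyst; that part of a forecast is a guess

* which one finishes higher in excess of right-handed substrate over left-handed substrate among what is left of the two ("neither" within 2 percentage points) (blue / grey / neither)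
* excess of right-handed substrate over left-handed substrate among what is left of the two at the end, blue
* excess of right-handed substrate over left-handed substrate among what is left of the two at the end, grey

For the next kinetic resolution I had to choose between 20 µM of precatalyst (blue) and 6.0 µM (grey). Dividing the two loss rates removes time, so I took the loss ratio φ, left-handed substrate lost per right-handed substrate lost: 12.5. At this low conversion it serves as a rough selectivity factor, and as a reading it carries that scatter. If p is the left-handed product as a fraction of both substrates charged, the excess is p − p/φ divided by the whole charge less p and p/φ.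

Holding the north-west rise from 2.00 h to 5.00 h steady up to 15 h gave blue p = 20.7%, so an excess of 24.5%. Scaling p by the precatalyst charge, which is a guess, gave grey p = 6.20% and an excess of 6.11%. That gap of 18 points stood against a margin of 2 points, so I chose blue.

The forecast, which said “This suggests saturation in partner”, also named blue, with 25% (17% to 34%) for blue and 7.5% (4% to 12%) for grey, both above mine.

The flask gave blue, with 34.3% for blue and 11.5% for grey.

    partner + protic impurity → quenched reagent (k = 8.08 L mol⁻¹ h⁻¹)
    partner + catalyst intermediate B → free catalyst + right-handed product (k = 155 L mol⁻¹ h⁻¹)
    free catalyst + left-handed substrate ⇌ catalyst intermediate A (K = 614 L mol⁻¹, k = 54000 L mol⁻¹ h⁻¹)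
    free catalyst + right-handed substrate ⇌ catalyst intermediate B (K = 83.0 L mol⁻¹, k = 5.37 × 10⁵ L mol⁻¹ h⁻¹)
    partner + catalyst intermediate A → free catalyst + left-handed product (k = 9380 L mol⁻¹ h⁻¹)
    precatalyst → free catalyst (k = 0.115 h⁻¹)

In blue, half of the quenching turnover up to 15 h was done by 3.19 h, but half of the turnover up to 15 h in the capture of left-handed substrate by free catalyst took until 8.15 h. At 8.15 h in blue, partner went 4.4 times faster into left-handed product than into quenched reagent. With blue's 25.6% of left-handed product, φ gives 32.6%. In the neighbour flask, which is blue with 24 mM of protic impurity, 13.9% of left-handed product gives 15.0% by φ; the computed excess is 16.1%.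

Readings and results are simulated with made-up constants, noise included.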